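**Strategy.** The route rests on cutting the C-6–C-7 bond of ring A. Ring A is a 2-benzoylcyclohexane-1,3,5-trione (oxygen on C-5, C-7 and C-8a, benzoyl on C-6), so this bond is a Claisen bond. The same carbon chain can therefore be written as a lactone isomer, a pyran-2,4-dione in which C-8 is ring carbon 3 and C-7 the lactone carbonyl. Methoxide turns that lactone into carbocyclic ring A in one operation and leaves the quaternary stereocentre untouched. The precursor is a 3-prenyl-3-alkyl-6-phenacylpyran-2,4-dione whose C-3 centre is set beforehand by palladium-catalysed asymmetric prenylation. Ring B and the free acid follow.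

Key step: step 9

Remarks on the chemistry:
- (S)-Lavandulol is taken as the enantiopure starting material. Its stereocentre is never touched; only the CIP descriptor changes (S in 1–5, R from 7 on).
- The ligand in step 8 is defined as the enantiomer that gives the (3R) centre of 16. The sense of induction on this enolate is not secured by a close analogue; it is assigned by a test reaction.
- Unactivated halides alkylate 4-hydroxy-2-pyranones mainly on oxygen, so the C-3 side chain is brought in through an acetoacetate.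
- The enoate is made by cross-metathesis only after the last amide-base step, because its γ-hydrogens would not tolerate LiN(i-Pr)2.
- Enolised polycarbonyl compounds are drawn as one tautomer.

**Step 1**
Reactants: 1 (S)-lavandulol
Product: 2 (S)-lavandulyl bromide, (5S)-5-(bromomethyl)-2,6-dimethylhepta-2,6-diene
Conditions: CBr4, PPh3, CH2Cl2, 0 °C
Reagents that add atoms: carbon tetrabromide, BrC(Br)(Br)Br
Why: Appel bromination substitutes only the primary CH2–OH carbon, so the neighbouring stereocentre is retained, and the bromide also masks the hydroxyl as a non-nucleophilic group for the oxidative step.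

**Step 2**
Reactants: 2 (S)-lavandulyl bromide
Product: 4 (3S)-3-(bromomethyl)-4-methylpent-4-enal, via epoxide 3 (not isolated)
Conditions: mCPBA (1.0 equiv), NaHCO3, CH2Cl2, 0 °C; solvent exchange; H5IO6, THF/H2O, 0 °C to rt
Reagents that add atoms: meta-chloroperoxybenzoic acid, O=C(OO)c1cccc(Cl)c1
Why: Prilezhaev epoxidation should pick the electron-richer trisubstituted alkene over the 1,1-disubstituted isopropenyl group (the epoxide centre is formed without control and is destroyed at once), and periodic acid then hydrolyses and cleaves the epoxide (Malaprade-type glycol cleavage) to the aldehyde with loss of acetone.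

**Step 3**
Reactants: 4 (3S)-3-(bromomethyl)-4-methylpent-4-enal
Product: 5 (3S)-3-(bromomethyl)-2-methylhexa-1,5-diene
Conditions: Ph3PCH3Br, KN(SiMe3)2, THF, 0 °C; then 4, −78 °C to 0 °C
Reagents that add atoms: methyltriphenylphosphonium bromide, C[P+](c1ccccc1)(c1ccccc1)c1ccccc1.[Br-]
Why: Wittig methylenation of an unhindered aldehyde at low temperature should outrun enolisation and alkylation of the ylide by the β-branched bromide, and the stereocentre is β to the carbonyl and not acidic.

**Step 4**
Reactants: 5 (3S)-3-(bromomethyl)-2-methylhexa-1,5-diene; 6 methyl acetoacetate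
Product: 7 methyl (4R)-2-acetyl-4-(prop-1-en-2-yl)hept-6-enoate (both C-2 epimers)
Conditions: NaH, 6 (2 equiv), DMF, 0 °C; then 5, 70 °C
Reagents that add atoms: none
Why: Acetoacetic ester alkylation (SN2 at a primary bromide by the weakly basic, chelated sodium enolate, which disfavours E2) forms the C–C bond at carbon; the new C-2 centre is uncontrolled and disappears in step 5.

**Step 5**
Reactants: 7 methyl (4R)-2-acetyl-4-(prop-1-en-2-yl)hept-6-enoate; 8 N-methoxy-N-methylacetamide
Product: 10 4-hydroxy-6-methyl-3-[(2R)-2-(prop-1-en-2-yl)pent-4-en-1-yl]-2H-pyran-2-one, via diketo ester 9 (not isolated)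
Conditions: NaH, THF, 0 °C; n-BuLi, 0 °C; 8, −78 to 0 °C; 1 M HCl work-up; then DBU, toluene, 80 °C
Reagents that add atoms: none
Why: Huckin–Weiler dianion γ-acylation with a Weinreb amide (the tetrahedral chelate prevents proton quench and over-addition) gives the 3,5-diketo ester, which should lactonise through its C-5 enol oxygen under DBU to the 4-hydroxy-2-pyranone.

**Step 6**
Reactants: 10 4-hydroxy-6-methyl-3-[(2R)-2-(prop-1-en-2-yl)pent-4-en-1-yl]-2H-pyran-2-one; 11 methyl benzoate
Product: 12 4-hydroxy-6-(2-oxo-2-phenylethyl)-3-[(2R)-2-(prop-1-en-2-yl)pent-4-en-1-yl]-2H-pyran-2-one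
Conditions: LiN(i-Pr)2 (3.3 equiv, commercial solution), THF, −78 to −20 °C; 11, −78 to 0 °C; 1 M HCl
Reagents that add atoms: none
Why: The O,C-dianion of a 4-hydroxy-6-methyl-2-pyranone is acylated by esters at the 6-methyl carbon (Claisen-type condensation of a polyanion, Harris), the third equivalent of base taking up the acidic phenacyl proton, and the molecule carries no ester or enoate at this stage.

**Step 7**
Reactants: 12 4-hydroxy-6-(2-oxo-2-phenylethyl)-3-[(2R)-2-(prop-1-en-2-yl)pent-4-en-1-yl]-2H-pyran-2-one; 13 methyl methacrylate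
Product: 14 methyl (2E,5R)-5-{[4-hydroxy-2-oxo-6-(2-oxo-2-phenylethyl)-2H-pyran-3-yl]methyl}-2,6-dimethylhepta-2,6-dienoate
Conditions: RuCl2(H2IMes)(=CH–C6H4-2-O-i-Pr) (second-generation Hoveyda–Grubbs catalyst, 5 mol%), 13 (10 equiv), 1,4-benzoquinone (10 mol%), CH2Cl2, 40 °C
Reagents that add atoms: none
Why: Olefin cross-metathesis of a monosubstituted alkene with a methacrylate should give the E-trisubstituted enoate under thermodynamic control, while the branched 1,1-disubstituted isopropenyl group is inert and cannot ring-close with the terminal alkene (it would give a cyclobutene).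

**Step 8**
Reactants: 14 methyl (2E,5R)-5-{[4-hydroxy-2-oxo-6-(2-oxo-2-phenylethyl)-2H-pyran-3-yl]methyl}-2,6-dimethylhepta-2,6-dienoate; 15 prenyl acetate
Product: 16 methyl (2E,5R)-2,6-dimethyl-5-{[(3R)-3-(3-methylbut-2-en-1-yl)-2,4-dioxo-6-(2-oxo-2-phenylethyl)-3,4-dihydro-2H-pyran-3-yl]methyl}hepta-2,6-dienoate
Conditions: Pd2(dba)3·CHCl3 (2.5 mol%), DACH-phenyl Trost ligand (7.5 mol%, enantiomer chosen for the (3R) product), 15 (1.05 equiv), Et3N (0.2 equiv), CH2Cl2, rt
Reagents that add atoms: none
Why: Tsuji–Trost asymmetric allylic alkylation of a 3-substituted 4-hydroxy-2-pyranone: O-allylation is reversible under zerovalent palladium so the C-3 product should accumulate, the soft enolate attacks the unsubstituted terminus of the prenyl–palladium complex, and the chiral ligand pocket selects the face of the planar enolate, which sets the quaternary centre (3R) under catalyst control.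

**Step 9 (key step)**
Reactants: 16 methyl (2E,5R)-2,6-dimethyl-5-{[(3R)-3-(3-methylbut-2-en-1-yl)-2,4-dioxo-6-(2-oxo-2-phenylethyl)-3,4-dihydro-2H-pyran-3-yl]methyl}hepta-2,6-dienoate
Product: 18 methyl (2E,5R)-5-{[(1S)-3-benzoyl-2-hydroxy-1-(3-methylbut-2-en-1-yl)-4,6-dioxocyclohex-2-en-1-yl]methyl}-2,6-dimethylhepta-2,6-dienoate, via triketo diester 17 (not isolated)
Conditions: NaOMe (4 equiv), MeOH, 0 °C to rt; cold 1 M HCl
Reagents that add atoms: none
Why: Methoxide adds to the lactone carbonyl (pyrandione C-2, the future C-7) and expels the diketone enolate, giving methyl ester 17 as a polyanion; the carbon between the benzoyl group and the adjacent ketone (future C-6) then attacks this ester and releases methoxide again. The closest known reaction is the base-induced conversion of 6-(2-oxoalkyl)-4-hydroxy-2-pyranones and of 3,5,7-triketo esters into acylphloroglucinols by Claisen cyclisation. Ring A closes in a 6-(enolendo)-exo-trig mode. No stereocentre is formed; the quaternary carbon (future C-8) has no α-hydrogen and none of its bonds is broken, so both existing centres should carry over unchanged. The step needs C-acylation to win over retro-Claisen cleavage at the quaternary β-dicarbonyl and over any other ring closure. The ketone next to the quaternary carbon is held as its enolate, every alternative carbanion could only form a four-membered ring, the quaternary carbon blocks the aldol mode, and the product leaves the equilibrium as its stabilised triketone enolate.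

**Step 10**
Reactants: 18 methyl (2E,5R)-5-{[(1S)-3-benzoyl-2-hydroxy-1-(3-methylbut-2-en-1-yl)-4,6-dioxocyclohex-2-en-1-yl]methyl}-2,6-dimethylhepta-2,6-dienoate; 19 prenal
Product: 21 methyl (2E,5R)-5-{[(8S)-6-benzoyl-7-hydroxy-2,2-dimethyl-8-(3-methylbut-2-en-1-yl)-5-oxo-5,8-dihydro-2H-chromen-8-yl]methyl}-2,6-dimethylhepta-2,6-dienoate, via dienone 20 (not isolated)
Conditions: ethylenediammonium diacetate (20 mol%), 19 (1.5 equiv), toluene, 60 °C
Reagents that add atoms: none
Why: Knoevenagel condensation at the only CH2 flanked by two carbonyls gives a 1-oxatriene that closes by reversible oxa-6π electrocyclisation, and closure through the C-8a oxygen should be preferred because it keeps the C-5 carbonyl inside the hydrogen-bonded 6-benzoyl triketone chelate.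

**Step 11**
Reactants: 21 methyl (2E,5R)-5-{[(8S)-6-benzoyl-7-hydroxy-2,2-dimethyl-8-(3-methylbut-2-en-1-yl)-5-oxo-5,8-dihydro-2H-chromen-8-yl]methyl}-2,6-dimethylhepta-2,6-dienoate
Product: 22 (2E,5R)-5-{[(8S)-6-benzoyl-7-hydroxy-2,2-dimethyl-8-(3-methylbut-2-en-1-yl)-5-oxo-5,8-dihydro-2H-chromen-8-yl]methyl}-2,6-dimethylhepta-2,6-dienoic acid (CNP0333091.1)
Conditions: LiOH·H2O (10 equiv), THF/MeOH/H2O, rt to 40 °C; 1 M HCl to pH 3, 0 °C
Reagents that add atoms: lithium hydroxide, [Li+].[OH-]
Why: Saponification (BAc2) of the methyl enoate; under base ring A sits as its triketone enolate, which should protect it against deacylation, and the quaternary centre cannot epimerise.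

**Compound list**

1 | (S)-lavandulol, (2S)-5-methyl-2-(prop-1-en-2-yl)hex-4-en-1-ol | C=C(C)[C@H](CC=C(C)C)CO | starting material
2 | (S)-lavandulyl bromide, (5S)-5-(bromomethyl)-2,6-dimethylhepta-2,6-diene | C=C(C)[C@H](CC=C(C)C)CBr | intermediate
3 | 3-[(2S)-2-(bromomethyl)-3-methylbut-3-en-1-yl]-2,2-dimethyloxirane (both epimers at the oxirane CH) | C=C(C)[C@H](CC1OC1(C)C)CBr | intermediate
4 | (3S)-3-(bromomethyl)-4-methylpent-4-enal | C=C(C)[C@H](CC=O)CBr | intermediate
5 | (3S)-3-(bromomethyl)-2-methylhexa-1,5-diene | C=C(C)[C@H](CC=C)CBr | intermediate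
6 | methyl acetoacetate (methyl 3-oxobutanoate) | CC(=O)CC(=O)OC | starting material
7 | methyl (4R)-2-acetyl-4-(prop-1-en-2-yl)hept-6-enoate (both C-2 epimers) | C=C(C)[C@H](CC=C)CC(C(C)=O)C(=O)OC | intermediate
8 | N-methoxy-N-methylacetamide | CC(=O)N(C)OC | starting material
9 | methyl (4R)-2-(3-oxobutanoyl)-4-(prop-1-en-2-yl)hept-6-enoate (both C-2 epimers) | C=C(C)[C@H](CC=C)CC(C(=O)CC(C)=O)C(=O)OC | intermediate
10 | 4-hydroxy-6-methyl-3-[(2R)-2-(prop-1-en-2-yl)pent-4-en-1-yl]-2H-pyran-2-one | C=C(C)[C@H](CC=C)CC1=C(O)C=C(C)OC1=O | intermediate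
11 | methyl benzoate | COC(=O)c1ccccc1 | starting material
12 | 4-hydroxy-6-(2-oxo-2-phenylethyl)-3-[(2R)-2-(prop-1-en-2-yl)pent-4-en-1-yl]-2H-pyran-2-one | C=C(C)[C@H](CC=C)CC1=C(O)C=C(CC(=O)c2ccccc2)OC1=O | intermediate
13 | methyl methacrylate | C=C(C)C(=O)OC | starting material
14 | methyl (2E,5R)-5-{[4-hydroxy-2-oxo-6-(2-oxo-2-phenylethyl)-2H-pyran-3-yl]methyl}-2,6-dimethylhepta-2,6-dienoate | C=C(C)[C@H](C/C=C(\C)C(=O)OC)CC1=C(O)C=C(CC(=O)c2ccccc2)OC1=O | intermediate
15 | prenyl acetate (3-methylbut-2-en-1-yl acetate) | CC(=O)OCC=C(C)C | starting material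
16 | methyl (2E,5R)-2,6-dimethyl-5-{[(3R)-3-(3-methylbut-2-en-1-yl)-2,4-dioxo-6-(2-oxo-2-phenylethyl)-3,4-dihydro-2H-pyran-3-yl]methyl}hepta-2,6-dienoate | C=C(C)[C@H](C/C=C(\C)C(=O)OC)C[C@@]1(CC=C(C)C)C(=O)OC(CC(=O)c2ccccc2)=CC1=O | intermediate
17 | methyl (2R)-2-[(2R,4E)-6-methoxy-5-methyl-6-oxo-2-(prop-1-en-2-yl)hex-4-en-1-yl]-2-(3-methylbut-2-en-1-yl)-3,5,7-trioxo-7-phenylheptanoate | C=C(C)[C@H](C/C=C(\C)C(=O)OC)C[C@@](CC=C(C)C)(C(=O)OC)C(=O)CC(=O)CC(=O)c1ccccc1 | intermediate
18 | methyl (2E,5R)-5-{[(1S)-3-benzoyl-2-hydroxy-1-(3-methylbut-2-en-1-yl)-4,6-dioxocyclohex-2-en-1-yl]methyl}-2,6-dimethylhepta-2,6-dienoate | C=C(C)[C@H](C/C=C(\C)C(=O)OC)C[C@@]1(CC=C(C)C)C(O)=C(C(=O)c2ccccc2)C(=O)CC1=O | intermediate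
19 | prenal (3-methylbut-2-enal) | CC(C)=CC=O | starting material
20 | methyl (2E,5R)-5-{[(1S)-3-benzoyl-2-hydroxy-1-(3-methylbut-2-en-1-yl)-5-(3-methylbut-2-en-1-ylidene)-4,6-dioxocyclohex-2-en-1-yl]methyl}-2,6-dimethylhepta-2,6-dienoate | C=C(C)[C@H](C/C=C(\C)C(=O)OC)C[C@@]1(CC=C(C)C)C(O)=C(C(=O)c2ccccc2)C(=O)C(=CC=C(C)C)C1=O | intermediate
21 | methyl (2E,5R)-5-{[(8S)-6-benzoyl-7-hydroxy-2,2-dimethyl-8-(3-methylbut-2-en-1-yl)-5-oxo-5,8-dihydro-2H-chromen-8-yl]methyl}-2,6-dimethylhepta-2,6-dienoate | C=C(C)[C@H](C/C=C(\C)C(=O)OC)C[C@@]1(CC=C(C)C)C(O)=C(C(=O)c2ccccc2)C(=O)C2=C1OC(C)(C)C=C2 | intermediate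
22 | (2E,5R)-5-{[(8S)-6-benzoyl-7-hydroxy-2,2-dimethyl-8-(3-methylbut-2-en-1-yl)-5-oxo-5,8-dihydro-2H-chromen-8-yl]methyl}-2,6-dimethylhepta-2,6-dienoic acid | C=C(C)[C@H](C/C=C(\C)C(=O)O)C[C@@]1(CC=C(C)C)C(O)=C(C(=O)c2ccccc2)C(=O)C2=C1OC(C)(C)C=C2 | target

**Step count**

Total: 11 steps. Longest linear sequence: 11 steps (1 to 22).

**Steps most likely to fail**

Step 9 (key step). Alkoxide may cleave the non-enolisable quaternary β-dicarbonyl by retro-Claisen fragmentation, or the sequence may stall after ring opening, before the carbon–carbon bond forms. The fallback sets out from 16 and separates ring opening from ring closure. The lactone is opened by methanol with catalytic 4-(dimethylamino)pyridine at room temperature, without strong base, and the triketo diester 17 is isolated this time. It is then closed by a magnesium-templated Claisen condensation (Mg(OMe)2, MeOH, 50 °C), in which the trioxo chain is held as a chelate and free alkoxide is kept low. The route is rejoined at 18. No compound outside the list is made.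

Step 8. The catalyst may discriminate poorly between the two faces of the planar pyranone enolate; attack at the substituted prenyl terminus or a second prenylation at the phenacyl carbon may also compete. The fallback sets out from 14 and gives up catalyst control. Prenylation with the achiral catalyst Pd(PPh3)4 and 15 in THF at 40 °C should give 16 together with its C-3 epimer, methyl (2E,5R)-2,6-dimethyl-5-{[(3S)-3-(3-methylbut-2-en-1-yl)-2,4-dioxo-6-(2-oxo-2-phenylethyl)-3,4-dihydro-2H-pyran-3-yl]methyl}hepta-2,6-dienoate F1. The two are diastereomers because of the side-chain centre and are separated by preparative chromatography. The route is rejoined at 16.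

Step 10. The oxatriene may close through the C-5 oxygen instead of the C-8a oxygen, which would place the pyran ring on the wrong side of ring A. The fallback sets out from 18 and fixes the oxygen–carbon bond before the carbon–carbon bond. The non-chelated oxygen para to the benzoyl group (the future O-1 on C-8a) is alkylated with 3-chloro-3-methylbut-1-yne (DBU, CuCl2 cat., MeCN, 0 °C). This should give the propargyl enol ether methyl (2E,5R)-5-{[(1S)-3-benzoyl-2-hydroxy-1-(3-methylbut-2-en-1-yl)-6-[(2-methylbut-3-yn-2-yl)oxy]-4-oxocyclohexa-2,5-dien-1-yl]methyl}-2,6-dimethylhepta-2,6-dienoate F2. The monovalent gold complex (Ph3P)AuNTf2 (CH2Cl2, rt) then closes the pyran by 6-endo-dig attack of the enol ether carbon C-4a on the alkyne, a known route from aryl propargyl ethers to 2H-chromenes that does not pass through the oxatriene. The route is rejoined at 21.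

**Further compounds**

F0 | step 9 | none | none
F1 | step 8 | methyl (2E,5R)-2,6-dimethyl-5-{[(3S)-3-(3-methylbut-2-en-1-yl)-2,4-dioxo-6-(2-oxo-2-phenylethyl)-3,4-dihydro-2H-pyran-3-yl]methyl}hepta-2,6-dienoate | C=C(C)[C@H](C/C=C(\C)C(=O)OC)C[C@]1(CC=C(C)C)C(=O)OC(CC(=O)c2ccccc2)=CC1=O
F2 | step 10 | methyl (2E,5R)-5-{[(1S)-3-benzoyl-2-hydroxy-1-(3-methylbut-2-en-1-yl)-6-[(2-methylbut-3-yn-2-yl)oxy]-4-oxocyclohexa-2,5-dien-1-yl]methyl}-2,6-dimethylhepta-2,6-dienoate | C=C(C)[C@H](C/C=C(\C)C(=O)OC)C[C@@]1(CC=C(C)C)C(O)=C(C(=O)c2ccccc2)C(=O)C=C1OC(C)(C)C#C
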